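Summer gets 0.500 M more L than dusk, and you want to know what that buys at the asked time.

common to all: E 0.80 M
- birch: L 1.3 M; D 0.40 M; run made earlier
- ash: L 2 M; D 0.40 M; run made earlier
- maple: L 1.7 M; D 0.40 M; run made earlier
- dusk: L 1.60 M; D 0.400 M; time 15 h
- summer: L 2.10 M; D 0.400 M; time 15 h

- birch (time / h: E / %, J / %): 1.00: 67.8, 14.1; 2.50: 49.9, 24.0; 5.00: 41.1, 32.1; 8.00: 35.8, 39.9; 10.0: 33.1, 45.8
- ash (time / h: E / %, J / %): 1.00: 59.3, 22.3; 2.50: 40.3, 39.6; 5.00: 25.5, 52.0; 8.00: 20.5, 62.0; 10.0: 18.0, 65.7
- maple (time / h: E / %, J / %): 0.833: 67.0, 15.8; 1.50: 53.3, 24.4; 3.00: 38.7, 35.1; 6.00: 30.3, 48.8; 10.0: 23.8, 58.3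

(readings scatter by 1 percentage point)

- part of the E that has reacted at the end, dusk
- part of the E that has reacted at the end, summer
- what raising the concentration of L from its lowest to its highest value here does to the part of the E that has reacted (changes below 5 percentage points count as none) (it falls / it rises / no change)

- on the list of suspects stand: E + L -> Z + J; E <-> X; L + D -> Q; L + Z <-> G
- what has gone from E into another species counts as reacted, even if it can come back

Take the numbers in turn. The ratio [X]/[E] says how much of the E not yet turned into J is free to meet L, so an error in it moves J itself as well as the split of the remainder. The rate constant says how soon you approach the ceiling. The L spent per J says where the ceiling stands: if Z binds a second L as G, dusk's ceiling on J falls from 150 %, which is no ceiling, to 75.0 %. That price is the number I test here.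

Ash tests it. Its first hour reads 0.175 M⁻¹ h⁻¹ per E and per L. Its last two readings, a rough slope, give:

two L per J: 0.166 M⁻¹ h⁻¹

one L per J: 0.0882 M⁻¹ h⁻¹

So I count two. Call the L cover the charged [L] minus the charged [D], over 2 times the charged [E]:

dusk: 75.0 %

summer: 106 %

Below 100 %, L is the limiting reagent for J. I commit to this: dusk's J stalls near its cover, summer's does not, and the gap widens with time.

The forecast gave 79.5 % for dusk, 87 % for summer and it rises, reading the slowing as “L being consumed by D and by Z”.

The flask gives 76.9 %, 86.9 % and it rises. The gap between the two flasks comes from the difference in [L]: summer with dusk's L stands at 76.9 % instead of 86.9 %.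

    E + L → Z + J (k = 0.00340 M⁻¹ min⁻¹)
    E ⇌ X (K = 0.620, k = 0.00490 min⁻¹)
    L + D → Q (k = 0.520 M⁻¹ min⁻¹)
    L + Z ⇌ G, settled at all times (K = 5000 M⁻¹)

Dusk's cover of 75.0 % shows after 150 h: J stands at 76.4 % with 0.269 % of its L charge free, while summer's reacted E reaches 99.3 %. Part of the toll is the binding: without L + Z ⇌ G, dusk at the asked time goes from 76.9 % to 86.6 %. A neighbour of dusk charged with 0.40 M of L has a cover of 0 %, and after 15.0 h it holds J at 1.68 %.

(The numbers in the tables come from a simulation from invented constants; scatter was added.)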